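**Assumption:** the target SMILES has no stereocentres (the molecule is achiral), so no enantiocontrol is needed and "single enantiomer" simply means the compound as drawn.

## Retrosynthetic overview

1. The depside aryl ester C–O bond is cut last: target ⇒ 3-chloro-2-hydroxy-4-methoxy-6-propylbenzoic acid (A ring) + benzyl 2,4-dihydroxy-6-propylbenzoate (B ring), followed by benzyl removal.
2. A ring: acid ⇐ aldehyde (chlorite oxidation) ⇐ selective 4-O-methylation ⇐ Vilsmeier formylation of 2-chloro-5-propylresorcinol. The chlorine is fixed between the two oxygens by making the resorcinol from 2,2-dichloro-5-propylcyclohexane-1,3-dione.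
3. That dione ring is formed first in its branch by Michael–Claisen annulation of hept-3-en-2-one with dimethyl malonate, then aromatised.
4. B ring: benzyl ester ⇐ divaric acid ⇐ methyl divarate ⇐ aromatisation of the Michael–Dieckmann adduct of methyl acetoacetate and methyl hex-2-enoate.
5. Each benzene ring is therefore built as a cyclohexane-1,3-dione and aromatised in its own branch; the two arenes are joined in the penultimate step.

## Branch A: the acid fragment

**Step 1**
Reactants: 1, malonic acid
Product: 2, dimethyl malonate
Conditions: MeOH, cat. H2SO4, reflux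
Reagents that add atoms: methanol, CO
Why: Fischer esterification, driven by excess methanol, gives the diester needed as the Michael donor.

**Step 2**
Reactants: 2, dimethyl malonate; 3, (E)-hept-3-en-2-one
Product: 4, 5-propylcyclohexane-1,3-dione
Conditions: NaOMe, MeOH, reflux; then aq. NaOH, reflux; then HCl, reflux (–CO2)
Reagents that add atoms: none
Why: Michael addition of the malonate to the enone, Claisen (Dieckmann-type) ring closure of the methyl ketone onto an ester, then saponification and decarboxylation (the dimedone-type annulation) give the 5-substituted dione.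

**Step 3**
Reactants: 4, 5-propylcyclohexane-1,3-dione
Product: 5, 2,2-dichloro-5-propylcyclohexane-1,3-dione
Conditions: SO2Cl2 (2.1 equiv), CH2Cl2, 0 °C → rt
Reagents that add atoms: sulfuryl chloride, O=S(=O)(Cl)Cl
Why: electrophilic α-chlorination occurs twice at C2, the enol carbon between the two carbonyls and the most nucleophilic position.

**Step 4**
Reactants: 5, 2,2-dichloro-5-propylcyclohexane-1,3-dione
Product: 6, 2-chloro-5-propylbenzene-1,3-diol
Conditions: dry HCl, DMF, 90–100 °C
Reagents that add atoms: none
Why: HCl-catalysed chlorine migration from C2 to C4 followed by dehydrochlorination and tautomerisation aromatises the ring, and the chlorine that remains sits between the two hydroxyls.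

**Step 5**
Reactants: 6, 2-chloro-5-propylbenzene-1,3-diol
Product: 7, 3-chloro-2,4-dihydroxy-6-propylbenzaldehyde
Conditions: POCl3, DMF, MeCN, 0 °C → rt; then H2O, 50 °C
Reagents that add atoms: N,N-dimethylformamide, CN(C)C=O (formyl carbon); water, O (carbonyl oxygen on iminium hydrolysis)
Why: Vilsmeier–Haack formylation of the symmetric chlororesorcinol can only occur at the two equivalent positions ortho/para to the hydroxyls, so one regioisomer forms.

**Step 6**
Reactants: 7, 3-chloro-2,4-dihydroxy-6-propylbenzaldehyde
Product: 8, 3-chloro-2-hydroxy-4-methoxy-6-propylbenzaldehyde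
Conditions: MeI (1.05 equiv), K2CO3 (1.0 equiv), acetone, rt
Reagents that add atoms: iodomethane, CI
Why: Williamson etherification is selective for the more acidic para-hydroxyl, because the 2-OH is hydrogen-bonded to the aldehyde.

**Step 7**
Reactants: 8, 3-chloro-2-hydroxy-4-methoxy-6-propylbenzaldehyde
Product: 9, 3-chloro-2-hydroxy-4-methoxy-6-propylbenzoic acid
Conditions: NaClO2, H2NSO3H, dioxane–H2O, 0 °C → rt
Reagents that add atoms: sodium chlorite, [Na+].[O-]Cl=O
Why: Lindgren (Pinnick-type) chlorite oxidation converts the aldehyde to the acid without touching the free phenol, with sulfamic acid scavenging HOCl so the open C5 position is not chlorinated.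

## Branch B: the phenol fragment

**Step 8**
Reactants: 10, (E)-hex-2-enoic acid
Product: 11, methyl (E)-hex-2-enoate
Conditions: MeOH, cat. H2SO4, reflux
Reagents that add atoms: methanol, CO
Why: Fischer esterification gives the Michael acceptor whose ester later serves as the Dieckmann electrophile.

**Step 9**
Reactants: 11, methyl (E)-hex-2-enoate; 12, methyl acetoacetate
Product: 13, methyl 2,4-dioxo-6-propylcyclohexane-1-carboxylate (racemic; exists mainly as the 4-hydroxy-2-oxo-cyclohex-3-ene enol)
Conditions: NaOMe, MeOH, reflux; then aq. HCl, 0 °C
Reagents that add atoms: none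
Why: Michael addition of the acetoacetate α-carbon to the enoate, then Dieckmann condensation of the acetyl methyl onto the enoate ester, closes the ring with the acetoacetate ester retained; the two stereocentres are racemic and are erased on aromatisation.

**Step 10**
Reactants: 13, methyl 2,4-dioxo-6-propylcyclohexane-1-carboxylate
Product: 14, methyl 2,4-dihydroxy-6-propylbenzoate
Conditions: Br2 (1.0 equiv), DMF, 0 °C → rt, then 80 °C
Reagents that add atoms: none
Why: α-bromination of the dione followed by thermal dehydrobromination and tautomerisation (halogenation–elimination aromatisation) gives the resorcylate, the temperature being kept below that needed for ester loss.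

**Step 11**
Reactants: 14, methyl 2,4-dihydroxy-6-propylbenzoate
Product: 15, 2,4-dihydroxy-6-propylbenzoic acid (divaric acid)
Conditions: KOH, DMSO–H2O, 90 °C, N2; then cold 2 M HCl
Reagents that add atoms: potassium hydroxide, [K+].[OH-]
Why: saponification of the hindered ester under forcing basic conditions, where the carboxylate does not decarboxylate, followed by cold acidification to avoid acid-promoted loss of CO2.

**Step 12**
Reactants: 15, 2,4-dihydroxy-6-propylbenzoic acid
Product: 16, benzyl 2,4-dihydroxy-6-propylbenzoate
Conditions: BnBr, KHCO3, DMF, rt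
Reagents that add atoms: benzyl bromide, BrCc1ccccc1
Why: bicarbonate deprotonates only the carboxylic acid, so SN2 O-alkylation gives the benzyl ester and leaves both phenols free.

## Fragment union and unmasking

**Step 13**
Reactants: 9, 3-chloro-2-hydroxy-4-methoxy-6-propylbenzoic acid; 16, benzyl 2,4-dihydroxy-6-propylbenzoate
Product: 17, benzyl 4-[(3-chloro-2-hydroxy-4-methoxy-6-propylbenzoyl)oxy]-2-hydroxy-6-propylbenzoate
Conditions: TFAA, toluene, rt
Reagents that add atoms: none
Why: the mixed trifluoroacetic anhydride of 9 acylates the free 4-OH of 16 (depside esterification), because the 2-hydroxyls of both partners are hydrogen-bonded to their ortho carbonyls and flanked by substituents.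

**Step 14**
Reactants: 17, benzyl 4-[(3-chloro-2-hydroxy-4-methoxy-6-propylbenzoyl)oxy]-2-hydroxy-6-propylbenzoate
Product: 18, 3-chlorodivaricatic acid, 4-[(3-chloro-2-hydroxy-4-methoxy-6-propylbenzoyl)oxy]-2-hydroxy-6-propylbenzoic acid
Conditions: H2 (1 atm), 10% Pd/C, EtOAc, rt, stopped after 1 equiv H2
Reagents that add atoms: none
Why: neutral hydrogenolysis cleaves the benzyl ester much faster than the aryl C–Cl bond and leaves the base-sensitive depside ester intact.

## Compound list

1 | malonic acid | OC(=O)CC(=O)O | starting material
2 | dimethyl malonate | COC(=O)CC(=O)OC | intermediate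
3 | (E)-hept-3-en-2-one | CCC/C=C/C(C)=O | starting material
4 | 5-propylcyclohexane-1,3-dione | CCCC1CC(=O)CC(=O)C1 | intermediate
5 | 2,2-dichloro-5-propylcyclohexane-1,3-dione | CCCC1CC(=O)C(Cl)(Cl)C(=O)C1 | intermediate
6 | 2-chloro-5-propylbenzene-1,3-diol | CCCc1cc(O)c(Cl)c(O)c1 | intermediate
7 | 3-chloro-2,4-dihydroxy-6-propylbenzaldehyde | CCCc1cc(O)c(Cl)c(O)c1C=O | intermediate
8 | 3-chloro-2-hydroxy-4-methoxy-6-propylbenzaldehyde | CCCc1cc(OC)c(Cl)c(O)c1C=O | intermediate
9 | 3-chloro-2-hydroxy-4-methoxy-6-propylbenzoic acid | CCCc1cc(OC)c(Cl)c(O)c1C(=O)O | intermediate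
10 | (E)-hex-2-enoic acid | CCC/C=C/C(=O)O | starting material
11 | methyl (E)-hex-2-enoate | CCC/C=C/C(=O)OC | intermediate
12 | methyl acetoacetate | COC(=O)CC(C)=O | starting material
13 | methyl 2,4-dioxo-6-propylcyclohexane-1-carboxylate (racemic, enol tautomer predominant) | CCCC1CC(=O)CC(=O)C1C(=O)OC | intermediate
14 | methyl 2,4-dihydroxy-6-propylbenzoate | CCCc1cc(O)cc(O)c1C(=O)OC | intermediate
15 | 2,4-dihydroxy-6-propylbenzoic acid | CCCc1cc(O)cc(O)c1C(=O)O | intermediate
16 | benzyl 2,4-dihydroxy-6-propylbenzoate | CCCc1cc(O)cc(O)c1C(=O)OCc1ccccc1 | intermediate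
17 | benzyl 4-[(3-chloro-2-hydroxy-4-methoxy-6-propylbenzoyl)oxy]-2-hydroxy-6-propylbenzoate | CCCc1cc(OC(=O)c2c(CCC)cc(OC)c(Cl)c2O)cc(O)c1C(=O)OCc1ccccc1 | intermediate
18 | 3-chlorodivaricatic acid | CCCc1cc(OC(=O)c2c(CCC)cc(OC)c(Cl)c2O)cc(O)c1C(=O)O | target

## Summary

**Total step count:** 14

**Longest linear sequence:** 9 (steps 1–7, 13, 14); the other branch is 7 (steps 8–12, 13, 14).

**Steps most likely to fail, with fallbacks:**

1. **Step 4** (chlorine shift and dehydrochlorination of the 2,2-dichlorodione): it may give over-chlorinated or dechlorinated resorcinols. Fallback: aromatise 4 with I2/MeOH to 1,3-dimethoxy-5-propylbenzene, then install chlorine by directed ortho-lithiation between the two methoxy groups (n-BuLi/TMEDA, C2Cl6). Continue with Rieche formylation, chlorite oxidation and BCl3 cleavage of the methoxy group ortho to the acid to reach 9.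
2. **Step 10** (Br2/DMF aromatisation with the ester kept): ring bromination or partial ester loss is possible. Fallback: run the same reaction to full decarboxylative aromatisation (160 °C) to give 5-propylresorcinol, then ortho-carboxylate with methyl magnesium carbonate (Kolbe–Schmitt type). This gives 15 directly and also bypasses the step 11 hydrolysis.
3. **Step 14** (hydrogenolysis in the presence of an aryl chloride): hydrodechlorination may compete. Fallback: carry the B ring as its allyl ester (allyl bromide/KHCO3 in step 12) and unmask after coupling with Pd(PPh3)4/PhSiH3, which involves no hydrogen and no nucleophilic base.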